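**Retrosynthetic overview**
1. End game: the C13 acetoxymethyl group comes from a temporary C11–Br handle (Stille coupling, then acetylation), and the C10–OH is unmasked last.
2. Key disconnection at C5=C6: the nine-membered oxacycle C8–C9–C10–C1–O–C4–C5–C6–C7 opens to aldehyde 16. One flask closes it by O-silylation, furan formation, vinylogous aldol addition and E1cB loss of silanolate.
3. Enabling feature: C6 is the γ-CH2 of the butenolide ring (O–C12(=O)–C11=C7–C6) and therefore a latent 2-silyloxyfuran nucleophile. C5 sits on the quaternary C4 of the dihydrofuran ring and is a non-enolisable aldehyde. The new ring holds C4 and C7 cis on C5=C6 (E), the geometry that open-chain condensations do not give.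
4. Aldehyde 16 comes from a C8–C9 boron aldol union of acetyl-dihydrofuran 6 with furaldehyde 10 (sets C8), followed by chelate-controlled methyl addition (sets C10). C4 comes from (S)-2-methylglycidol.
5. Ring order: dihydrofuran (step 3); butenolide (present in 7, masked as a furan in 10–14); nine-membered ring last (step 13).

Key step: step 13

Remark: germacrane numbering is used (C1=C2 enol ether, C4 quaternary O-carbon, C5=C6 alkylidene, C7=C11 butenolide alkene, C8 ester carbinol, C10 tertiary carbinol, C12 lactone C=O, C13 CH2OAc), and (−)-Ipc2BCl is assumed to direct attack to the Re face of aldehyde 10; if the sense is opposite, the (+)-reagent is used.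

Step 1
Reactants: 1 (S)-2-methylglycidol
Product: 2 (R)-tert-butyldimethyl[(2-methyloxiran-2-yl)methoxy]silane
Conditions: TBSCl, imidazole, CH2Cl2, 0 °C → rt
Reagents that add atoms: tert-butyldimethylsilyl chloride, CC(C)(C)[Si](C)(C)Cl
Why: Standard O-silylation of the primary alcohol; no bond to the future C4 centre is touched (the descriptor changes only through CIP ranking).

Step 2
Reactants: 2 (R)-tert-butyldimethyl[(2-methyloxiran-2-yl)methoxy]silane
Product: 3 (R)-1-(tert-butyldimethylsilyloxy)-2-methylpent-4-yn-2-ol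
Conditions: lithium acetylide·ethylenediamine, DMSO, rt; H2O
Reagents that add atoms: lithium acetylide–ethylenediamine complex, [Li]C#C.NCCN
Why: SN2 epoxide opening by acetylide at the unhindered CH2 terminus of the 2,2-disubstituted oxirane, so the C4–O bond and its configuration are retained.

Step 3
Reactants: 3 (R)-1-(tert-butyldimethylsilyloxy)-2-methylpent-4-yn-2-ol
Product: 4 (R)-tert-butyldimethyl[(2-methyl-2,3-dihydrofuran-2-yl)methoxy]silane
Conditions: Mo(CO)6 (25 mol %), Et3N, Et2O, hν (350 nm), rt
Reagents that add atoms: none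
Why: Molybdenum-vinylidene cycloisomerisation of a 1-alkyn-4-ol; the tertiary hydroxyl adds to the vinylidene carbon and gives the endocyclic enol ether (first ring).

Step 4
Reactants: 4 (R)-tert-butyldimethyl[(2-methyl-2,3-dihydrofuran-2-yl)methoxy]silane
Product: 6 1-[(5R)-5-(tert-butyldimethylsilyloxymethyl)-5-methyl-4,5-dihydrofuran-2-yl]ethan-1-one, via lithiated dihydrofuran 5 (not isolated)
Conditions: t-BuLi, THF, −78 → 0 °C; MeC(O)N(OMe)Me, −78 °C → rt; H2O
Reagents that add atoms: N-methoxy-N-methylacetamide, CC(=O)N(C)OC; tert-butyllithium, [Li]C(C)(C)C (lithium of 5 only)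
Why: α-Lithiation of the cyclic enol ether at the sp2 C–H next to oxygen, then Weinreb ketone synthesis, which stops at the ketone through the chelated tetrahedral adduct.

Step 5
Reactants: 7 3,4-dibromofuran-2(5H)-one
Product: 8 3-bromo-4-vinylfuran-2(5H)-one
Conditions: CH2=CHSnBu3, PdCl2(PhCN)2 (5 mol %), AsPh3 (10 mol %), NMP, rt
Reagents that add atoms: tributyl(vinyl)stannane, C=C[Sn](CCCC)(CCCC)CCCC
Why: Site-selective Stille coupling; oxidative addition occurs at the more electrophilic β-C–Br bond, the known preference of this dibromide.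

Step 6
Reactants: 8 3-bromo-4-vinylfuran-2(5H)-one
Product: 9 4-bromo-5-oxo-2,5-dihydrofuran-3-carbaldehyde
Conditions: O3, CH2Cl2, −78 °C; Me2S
Reagents that add atoms: ozone, [O-][O+]=O
Why: Ozonolysis with reductive work-up cleaves the terminal vinyl group, while the bromine-bearing, tetrasubstituted, electron-poor ring alkene is far less reactive.

Step 7
Reactants: 9 4-bromo-5-oxo-2,5-dihydrofuran-3-carbaldehyde
Product: 10 4-bromo-5-(triisopropylsilyloxy)furan-3-carbaldehyde
Conditions: TIPSOTf, Et3N, CH2Cl2, 0 °C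
Reagents that add atoms: triisopropylsilyl triflate, CC(C)[Si](C(C)C)(C(C)C)OS(=O)(=O)C(F)(F)F
Why: Soft enolisation and O-silylation give the aromatic 2-silyloxyfuran, which masks the lactone and its acidic γ-CH2 for the enolate and Grignard steps and is stabilised by the formyl group.

Step 8
Reactants: 6 1-[(5R)-5-(tert-butyldimethylsilyloxymethyl)-5-methyl-4,5-dihydrofuran-2-yl]ethan-1-one; 10 4-bromo-5-(triisopropylsilyloxy)furan-3-carbaldehyde
Product: 12 (3R)-3-[4-bromo-5-(triisopropylsilyloxy)furan-3-yl]-1-[(5R)-5-(tert-butyldimethylsilyloxymethyl)-5-methyl-4,5-dihydrofuran-2-yl]-3-hydroxypropan-1-one, via diisopinocampheylboron enolate 11 (not isolated)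
Conditions: (−)-Ipc2BCl, Et3N, Et2O, −78 → 0 °C; 10, −78 → −20 °C; pH 7 buffer/MeOH (non-oxidative work-up)
Reagents that add atoms: (−)-B-chlorodiisopinocampheylborane, ClB([C@@H]1C[C@@H]2C[C@H]([C@H]1C)C2(C)C)[C@@H]1C[C@@H]2C[C@H]([C@H]1C)C2(C)C (boryl group of 11 only)
Why: Diisopinocampheylboron-mediated asymmetric aldol reaction of a methyl ketone; enolate 11 adds through a cyclic transition state to the Re face of 10 under reagent control and sets C8 as R, and because the remote C4 centre exerts no bias, any minor isomer is a separable diastereomer.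

Step 9
Reactants: 12 the (3R)-β-hydroxy ketone
Product: 13 (2S,4R)-4-[4-bromo-5-(triisopropylsilyloxy)furan-3-yl]-2-[(5R)-5-(tert-butyldimethylsilyloxymethyl)-5-methyl-4,5-dihydrofuran-2-yl]butane-2,4-diol
Conditions: MeMgBr (3 equiv), CH2Cl2/Et2O, −78 °C; pH 7 buffer
Reagents that add atoms: methylmagnesium bromide, C[Mg]Br
Why: Chelation-controlled Grignard 1,2-addition; the C8 magnesium alkoxide binds the C10 carbonyl in a six-membered chelate with the furyl group equatorial, and external MeMgBr attacks axially to give the 8,10-syn diol, i.e. C10 as S.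

Step 10
Reactants: 13 the (2S,4R)-diol
Product: 14 (1R,3S)-1-[4-bromo-5-(triisopropylsilyloxy)furan-3-yl]-3-[(5R)-5-(tert-butyldimethylsilyloxymethyl)-5-methyl-4,5-dihydrofuran-2-yl]-3-hydroxybutyl methacrylate
Conditions: methacrylic anhydride, Et3N, DMAP (cat.), CH2Cl2, 0 °C
Reagents that add atoms: methacrylic anhydride, C=C(C)C(=O)OC(=O)C(C)=C
Why: DMAP-catalysed acylation distinguishes the secondary C8 hydroxyl from the hindered tertiary C10 hydroxyl on steric grounds.

Step 11
Reactants: 14 the silylated methacrylate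
Product: 15 (1R,3S)-1-(4-bromo-5-oxo-2,5-dihydrofuran-3-yl)-3-hydroxy-3-[(5R)-5-(hydroxymethyl)-5-methyl-4,5-dihydrofuran-2-yl]butyl methacrylate
Conditions: TBAF/AcOH (1:1), THF, 0 °C → rt
Reagents that add atoms: none
Why: Buffered fluoride desilylation removes the primary TBS ether and the furan O-TIPS group together; the furanolate is protonated at C6 to return the conjugated butenolide, and the buffer spares the ester and the enol ether.

Step 12
Reactants: 15 the bromobutenolide diol
Product: 16 (1R,3S)-1-(4-bromo-5-oxo-2,5-dihydrofuran-3-yl)-3-[(5R)-5-formyl-5-methyl-4,5-dihydrofuran-2-yl]-3-hydroxybutyl methacrylate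
Conditions: Dess–Martin periodinane, pyridine, CH2Cl2, 0 °C → rt
Reagents that add atoms: none
Why: Dess–Martin oxidation of the only primary alcohol; the tertiary C10–OH cannot be oxidised and cannot form a hemiacetal with C5, because that would put C1=C2 at the bridgehead of a bicyclo[3.2.1] system.

Step 13
Reactants: 16 the aldehyde
Product: 19 (4R,5E,8R,10S)-11-bromo-1,4-epoxy-8-methacryloyloxy-10-triethylsilyloxy-13-norgermacra-1,5,7(11)-trien-12,6-olide, via bis-TES silyloxyfuran aldehyde 17 (not isolated), via macrocyclic aldol TES ether 18 (not isolated)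
Conditions: TESOTf (4 equiv), i-Pr2NEt (8 equiv), CH2Cl2 (1 mM, slow addition of 16), −78 → 0 °C; then DBU (3 equiv), 0 °C → rt
Reagents that add atoms: triethylsilyl triflate, CC[Si](CC)(CC)OS(=O)(=O)C(F)(F)F
Why: TESOTf/i-Pr2NEt caps the C10 hydroxyl and soft-enolises the bromobutenolide at its γ-CH2 (C6) to the aromatic 2-silyloxyfuran 17, whose C6 attacks the silyl-activated, non-enolisable C5 aldehyde (vinylogous Mukaiyama aldol) to give silyl ether 18, after which DBU removes the doubly activated C6–H and expels triethylsilanolate (E1cB) to leave C5=C6. The closest known reaction is the one-pot silyl triflate/amine-then-DBU condensation of furan-2(5H)-ones with aldehydes to γ-alkylidenebutenolides, run here intramolecularly at high dilution. The nine-membered oxacycle closes in a 9-(enolendo)-exo-trig mode and the ten-membered carbocycle C1–C10 closes with it; only five tether bonds can rotate, because C1/O/C4 lie in the dihydrofuran and C6/C7 in the furan, and the fully substituted C4 and C10 add a gem-dialkyl effect. No lasting stereocentre is created: the C5 and C6 centres of 18 are erased, and the alkene geometry is set by the ring, since only the isomer with C4 and C7 cis (E) lets the four-atom bridge O–C1–C10–C9 span C4 to C8 without severe strain, whereas open-chain condensations give the Z isomer. The step needs C6 to attack C5 rather than C1, which the excess amine secures by keeping the enol ether C1=C2 unprotonated; bromine at C11 in place of CH2OAc removes the vinylogous β-leaving group that a silyloxyfuran would expel, and the C8 ester sits at a furan position not conjugated with the C12 oxygen donor.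

Step 14
Reactants: 19 the bromo macrocycle
Product: 20 (4R,5E,8R,10S)-1,4-epoxy-13-hydroxy-8-methacryloyloxy-10-triethylsilyloxygermacra-1,5,7(11)-trien-12,6-olide
Conditions: Bu3SnCH2OH, Pd(PPh3)4 (10 mol %), dioxane, 80 °C
Reagents that add atoms: (tributylstannyl)methanol, OC[Sn](CCCC)(CCCC)CCCC
Why: Stille hydroxymethylation; oxidative addition at the only C–Br bond (electron-poor α-bromobutenolide) replaces the temporary bromine with C13.

Step 15
Reactants: 20 the C13 alcohol
Product: 21 (4R,5E,8R,10S)-13-acetoxy-1,4-epoxy-8-methacryloyloxy-10-triethylsilyloxygermacra-1,5,7(11)-trien-12,6-olide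
Conditions: Ac2O, pyridine, DMAP (cat.), CH2Cl2, 0 °C
Reagents that add atoms: acetic anhydride, CC(=O)OC(C)=O
Why: Simple acetylation of the only free hydroxyl group under mildly basic conditions that the enol ether tolerates.

Step 16
Reactants: 21 the C10 TES ether
Product: 22 (4R,5E,8R,10S)-13-acetoxy-1,4-epoxy-10-hydroxy-8-methacryloyloxygermacra-1,5,7(11)-trien-12,6-olide (CNP0394509.1)
Conditions: Et3N·3HF, THF, 0 °C → rt
Reagents that add atoms: none
Why: Fluoride cleavage of the tertiary TES ether with a nearly neutral HF source, which should spare both esters, the alkylidene butenolide and the acid-labile α-hydroxy enol ether.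

**Compound list**
1 | (S)-2-methylglycidol | C1[C@](C)(CO)O1 | starting material
2 | (R)-tert-butyldimethyl[(2-methyloxiran-2-yl)methoxy]silane | C1[C@](C)(CO[Si](C)(C)C(C)(C)C)O1 | intermediate
3 | (R)-1-(tert-butyldimethylsilyloxy)-2-methylpent-4-yn-2-ol | C#CC[C@](C)(CO[Si](C)(C)C(C)(C)C)O | intermediate
4 | (R)-tert-butyldimethyl[(2-methyl-2,3-dihydrofuran-2-yl)methoxy]silane | C1=CC[C@](C)(CO[Si](C)(C)C(C)(C)C)O1 | intermediate
5 | 5-lithio derivative of 4 | [Li]C1=CC[C@](C)(CO[Si](C)(C)C(C)(C)C)O1 | intermediate
6 | 1-[(5R)-5-(tert-butyldimethylsilyloxymethyl)-5-methyl-4,5-dihydrofuran-2-yl]ethan-1-one | CC(=O)C1=CC[C@](C)(CO[Si](C)(C)C(C)(C)C)O1 | intermediate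
7 | 3,4-dibromofuran-2(5H)-one | O=C1OCC(Br)=C1Br | starting material
8 | 3-bromo-4-vinylfuran-2(5H)-one | C=CC1=C(Br)C(=O)OC1 | intermediate
9 | 4-bromo-5-oxo-2,5-dihydrofuran-3-carbaldehyde | O=CC1=C(Br)C(=O)OC1 | intermediate
10 | 4-bromo-5-(triisopropylsilyloxy)furan-3-carbaldehyde | O=Cc1coc(O[Si](C(C)C)(C(C)C)C(C)C)c1Br | intermediate
11 | diisopinocampheylboron enolate of 6 | C=C(OB([C@@H]1C[C@@H]2C[C@H]([C@H]1C)C2(C)C)[C@@H]1C[C@@H]2C[C@H]([C@H]1C)C2(C)C)C1=CC[C@](C)(CO[Si](C)(C)C(C)(C)C)O1 | intermediate
12 | (3R)-aldol adduct (β-hydroxy ketone) | O[C@@H](c1coc(O[Si](C(C)C)(C(C)C)C(C)C)c1Br)CC(=O)C1=CC[C@](C)(CO[Si](C)(C)C(C)(C)C)O1 | intermediate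
13 | (2S,4R)-syn-diol | O[C@@H](c1coc(O[Si](C(C)C)(C(C)C)C(C)C)c1Br)C[C@](C)(O)C1=CC[C@](C)(CO[Si](C)(C)C(C)(C)C)O1 | intermediate
14 | C8 methacrylate, silylated | C=C(C)C(=O)O[C@@H](c1coc(O[Si](C(C)C)(C(C)C)C(C)C)c1Br)C[C@](C)(O)C1=CC[C@](C)(CO[Si](C)(C)C(C)(C)C)O1 | intermediate
15 | bromobutenolide diol | C=C(C)C(=O)O[C@@H](C1=C(Br)C(=O)OC1)C[C@](C)(O)C1=CC[C@](C)(CO)O1 | intermediate
16 | bromobutenolide aldehyde | C=C(C)C(=O)O[C@@H](C1=C(Br)C(=O)OC1)C[C@](C)(O)C1=CC[C@](C)(C=O)O1 | intermediate
17 | bis-TES silyloxyfuran aldehyde | C=C(C)C(=O)O[C@@H](c1coc(O[Si](CC)(CC)CC)c1Br)C[C@](C)(O[Si](CC)(CC)CC)C1=CC[C@](C)(C=O)O1 | intermediate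
18 | macrocyclic aldol TES ether (C5, C6 undefined) | C=C(C)C(=O)O[C@@H]1C[C@](C)(O[Si](CC)(CC)CC)C2=CC[C@](C)(C(O[Si](CC)(CC)CC)C3OC(=O)C(Br)=C31)O2 | intermediate
19 | bromo macrocycle, C10 TES ether | C=C(C)C(=O)O[C@@H]1C[C@](C)(O[Si](CC)(CC)CC)C2=CC[C@](C)(/C=C3/OC(=O)C(Br)=C31)O2 | intermediate
20 | C13 alcohol, C10 TES ether | C=C(C)C(=O)O[C@@H]1C[C@](C)(O[Si](CC)(CC)CC)C2=CC[C@](C)(/C=C3/OC(=O)C(CO)=C31)O2 | intermediate
21 | C13 acetate, C10 TES ether | C=C(C)C(=O)O[C@@H]1C[C@](C)(O[Si](CC)(CC)CC)C2=CC[C@](C)(/C=C3/OC(=O)C(COC(C)=O)=C31)O2 | intermediate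
22 | CNP0394509.1 | C=C(C)C(=O)O[C@@H]1C[C@](C)(O)C2=CC[C@](C)(/C=C3/OC(=O)C(COC(C)=O)=C31)O2 | target

**Totals**
Total step count: 16. Longest linear sequence: 13 steps (steps 1–4 and 8–16).

**Steps most likely to fail**

1. Step 13. Oligomerisation may outrun the slow medium-ring closure, the aldol addition may revert before silyl trapping, or adventitious acid may protonate the enol ether so that C6 attacks C1 instead of C5. The fallback sets out from 15, returns at 19, and replaces the aldol manifold with an irreversible phosphonate olefination.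
   - Diol 15 is treated with TESOTf/i-Pr2NEt at −78 °C to give the tris-TES silyloxyfuran F1.
   - F1 is brominated in the same flask at C6 with NBS at −78 °C, the silyloxyfuran being by far the most nucleophilic π system, to give the γ-bromobutenolide F2.
   - An Arbuzov reaction with P(OMe)3 gives the C6 phosphonate F3.
   - Swern conditions convert the primary TES ether directly into the aldehyde phosphonate F4 and leave the tertiary TES ether in place.
   - Slow addition of F4 to LiCl/DBU in MeCN closes the same ring by an intramolecular Horner–Wadsworth–Emmons reaction and delivers 19.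

2. Step 9. Facial selectivity at C10 may be poor if the magnesium chelate is loose, and the magnesium aldolate may undergo retro-aldol cleavage. The fallback sets out from 12, returns at 14, and uses catalyst control in place of chelate control.
   - Adduct 12 is first acylated (methacrylic anhydride, DMAP) to the β-methacryloyloxy ketone F5.
   - The methyl group is then added with Me2Zn/Ti(Oi-Pr)4 and a catalytic camphorsulfonamide-derived bis(sulfonamide) diol ligand, using the antipode that gives 10S. These conditions tolerate the ester, the bromide and the silyloxyfuran and give 14 directly.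

3. Step 14. Transmetalation of the hydroxymethyl stannane may be slow at temperatures the macrocycle tolerates, which would allow protodebromination or palladium-induced ionisation of the allylic C8 ester. The fallback sets out from 19, returns at 20, and uses carbonylation followed by reduction in place of direct CH2OH transfer.
   - Pd(PPh3)4, CO (1 atm) and slowly added Bu3SnH at 50 °C formylate the C–Br bond to give the α-formyl butenolide F6.
   - Luche reduction (NaBH4, CeCl3·7H2O, MeOH, −78 °C) converts F6 into 20.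

**Further compounds**
F1 | step 13 | tris-TES silyloxyfuran | C=C(C)C(=O)O[C@@H](c1coc(O[Si](CC)(CC)CC)c1Br)C[C@](C)(O[Si](CC)(CC)CC)C1=CC[C@](C)(CO[Si](CC)(CC)CC)O1
F2 | step 13 | γ-bromobutenolide (C6 undefined) | C=C(C)C(=O)O[C@@H](C1=C(Br)C(=O)OC1Br)C[C@](C)(O[Si](CC)(CC)CC)C1=CC[C@](C)(CO[Si](CC)(CC)CC)O1
F3 | step 13 | C6 dimethyl phosphonate | C=C(C)C(=O)O[C@@H](C1=C(Br)C(=O)OC1P(=O)(OC)OC)C[C@](C)(O[Si](CC)(CC)CC)C1=CC[C@](C)(CO[Si](CC)(CC)CC)O1
F4 | step 13 | aldehyde phosphonate | C=C(C)C(=O)O[C@@H](C1=C(Br)C(=O)OC1P(=O)(OC)OC)C[C@](C)(O[Si](CC)(CC)CC)C1=CC[C@](C)(C=O)O1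
F5 | step 9 | β-methacryloyloxy ketone | C=C(C)C(=O)O[C@@H](c1coc(O[Si](C(C)C)(C(C)C)C(C)C)c1Br)CC(=O)C1=CC[C@](C)(CO[Si](C)(C)C(C)(C)C)O1
F6 | step 14 | α-formyl butenolide macrocycle | C=C(C)C(=O)O[C@@H]1C[C@](C)(O[Si](CC)(CC)CC)C2=CC[C@](C)(/C=C3/OC(=O)C(C=O)=C31)O2
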